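- The easy mistake is to stretch the steep start of this flask out to 25 min and expect no starting material at all, but the delta run, which is this very flask followed so far, stops falling near 4.2%.

| flask | starting material | second substrate | gas | remark | time |
|---|---|---|---|---|---|
| delta | 0.11 M | 0.11 M | 10 mM (held) | the very flask that is asked about, followed so far |  |
| flask | 0.11 M | 0.110 M | 10 mM (held) |  | 25 min |

delta run (percent of the starting material charged)

| time / min | starting material / % | target / % |
|---|---|---|
| 0.250 | 86.8 | 13.7 |
| 0.667 | 62.8 | 37.2 |
| 1.33 | 32.9 | 67.3 |
| 2.00 | 15.1 | 85.2 |
| 2.50 | 8.4 | 91.2 |
| 4.00 | 4.8 | 95.5 |
| 5.00 | 4.2 | 95.2 |

(readings scatter by 0.3 percentage points)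

- at the start none of the gas is in solution
- the reaction counts as stopped when no species that holds the starting material changes by six tenths of a point or more over the second half of the time

- why nothing more happens at 25 min, or that something still does (all of the starting material has reacted / it is still moving / forward and back rates have come level)
- how much of the starting material has reacted by 25 min
- how much target there is at 25 min, in percent of the starting material charged

- First instants: no gas is in solution, yet target already stands at 13.7% by 0.250 min. The held gas level is 9.09% of the starting material charge, so if the gas is consumed, its supply must keep running through the conversion.
- Middle: starting material goes from 62.8% at 0.667 min to 32.9% at 1.33 min. Target rises to match, and the two add up to 100.2%, so we see no side product taking starting material.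
- End: starting material reads 8.4%, 4.8%, then 4.2%. The last step is 0.6 percentage points against a scatter of 0.3 points, so the curve is level within what the readings can show.
- What we freeze: the gas is held, so we take the gas level in solution as constant late in the run. Each direction of a reversible step is then pseudo-first-order, and target over starting material stops moving. The last readings of the delta run give 22.7 for target over starting material, and we call this the plateau ratio, a reading that carries their scatter.
- Our reckoning: the share left is one over one plus that ratio, or 4.22%, so 95.8% has reacted and, with the balance closed, is target.
- The forecast expects the flask “to sit at equilibrium by 25 min”: forward and back rates have come level, 96% reacted, 95.7% target.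

    gas ⇌ coupling partner, rate k1*(csat - [coupling partner]) (kL = 0.160 s⁻¹)
    second substrate + coupling partner ⇌ second product (K = 190 M⁻¹, k = 0.130 M⁻¹ s⁻¹)
    starting material + coupling partner ⇌ target (K = 2300 M⁻¹, k = 4.30 M⁻¹ s⁻¹)

The flask gives 95.8% reacted and 95.8% target at 25 min: forward and back rates have come level. The quantity we froze is the coupling partner, which stands in this flask at 0.00994 M by 25.0 min against a ceiling of 10 mM. The neighbour flask, charged with 0.044 M of second substrate, holds 0.00998 M of coupling partner. For that neighbour the plateau ratio of 22.7 puts the starting material left at 4.22%, and the neighbour flask holds 4.2%.

The readings were generated by integration from invented constants; the scatter is artificial.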